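**Retrosynthetic overview**
- The target is an acyclic, achiral ester. No ring is formed at any stage (the phenyl ring is bought with 2-phenylethanol) and there is no stereocentre to set.
- Key disconnection (new step): the C2–C3 bond of the C23 acyl chain. It is cut into a henicosyl (C21) radical, released with loss of CO2 from the N-hydroxyphthalimide ester of C22 behenic acid, and the zinc enolate of 2-phenylethyl acetate. Net result: one-carbon homologation plus esterification of a commodity even-chain acid, without diazo chemistry and without the odd-chain C23 acid.
- The zinc enolate comes from Zn insertion into 2-phenylethyl bromoacetate, which comes from 2-phenylethanol and bromoacetyl bromide (this makes the ester C–O bond).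
- The redox-active ester comes from docosanoic acid and N-hydroxyphthalimide.
- Order: two short arms (one step and two steps) are joined in the final Ni-catalysed coupling.

Assumption: the target has no stereocentre and no stereogenic double bond, so the "single enantiomer" is the achiral compound itself and no stereocontrol is needed.

**Route**

Step 1
Reactants: 1 docosanoic acid (behenic acid); 2 N-hydroxyphthalimide
Product: 3 1,3-dioxoisoindolin-2-yl docosanoate (N-(docosanoyloxy)phthalimide)
Conditions: DIC (1.1 equiv), DMAP (10 mol%), CH2Cl2/THF 4:1, 23 °C, 4 h; filter off urea, recrystallise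
Reagents that add atoms: none
Why: Steglich-type carbodiimide esterification, in which DIC turns the acid into an O-acylisourea and DMAP relays the acyl group to the acidic N–OH of 2 while the urea precipitates; no stereocentre is involved.

Step 2
Reactants: 4 2-phenylethanol; 5 bromoacetyl bromide
Product: 6 2-phenylethyl 2-bromoacetate
Conditions: NaHCO3 (solid, 1.5 equiv), CH2Cl2, 0 → 23 °C, 2 h
Reagents that add atoms: none
Why: Nucleophilic acyl substitution (O-acylation of a primary alcohol by an acyl bromide), where the acyl C–Br is far more electrophilic than the CH2–Br and solid bicarbonate removes HBr without a nucleophilic amine that could attack the α-carbon.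

Step 3
Reactants: 6 2-phenylethyl 2-bromoacetate
Product: 7 bromo[2-oxo-2-(2-phenylethoxy)ethyl]zinc (Reformatsky reagent)
Conditions: Zn dust (1.5 equiv, activated with 3 mol% BrCH2CH2Br and 3 mol% TMSCl), THF, 40 °C, 1 h; filtered from excess Zn under Ar, titrated (I2), kept as a ca. 0.8 M THF solution at 0 °C
Reagents that add atoms: zinc, [Zn]
Why: Reformatsky reagent formation by oxidative insertion of activated Zn(0) into the α-carbonyl C–Br bond; the C-bound bromozinc ester enolate is too weak a nucleophile to attack its own ester at or below 40 °C, so it keeps as a THF solution.

Step 4
Reactants: 3 1,3-dioxoisoindolin-2-yl docosanoate; 7 bromo[2-oxo-2-(2-phenylethoxy)ethyl]zinc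
Product: 8 2-phenylethyl tricosanoate
Conditions: 7 (2.0 equiv), NiCl2·glyme (10 mol%), 4,4'-di-tert-butyl-2,2'-bipyridine (20 mol%), THF/DMA 3:2, 25 °C, 12 h; then aq. NH4Cl
Reagents that add atoms: none
Why: Proposed new method: Ni-catalysed decarboxylative alkoxycarbonylmethylation of a redox-active ester with a zinc ester enolate (a Reformatsky reagent as the nucleophile of a decarboxylative sp3–sp3 Negishi coupling, i.e. a diazo-free one-carbon homologation/esterification of the acid); 7 transmetalates to (dtbbpy)Ni to give a C-bound Ni(I) enolate that reduces 3 by single-electron transfer, the radical anion of 3 loses phthalimide anion and CO2 to give the primary henicosyl radical, this radical is captured by the Ni(II) enolate, and the resulting alkyl(α-ester-alkyl)Ni(III) species (the same kind of intermediate that closes the C–C bond in Ni-catalysed Negishi alkylations of α-bromo carbonyl compounds) reductively eliminates the new C2–C3 bond and returns Ni(I); the Ni–CH2CO2R fragment has no β-hydrogen, the soft bromozinc enolate should leave the ester and imide carbonyls alone at 25 °C, and no stereocentre is formed; closest known reaction type: Ni-catalysed decarboxylative Negishi alkyl–alkyl coupling of N-acyloxyphthalimides with alkylzinc reagents.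

**Compound list**

1 | docosanoic acid (behenic acid) | CCCCCCCCCCCCCCCCCCCCCC(=O)O | starting material
2 | N-hydroxyphthalimide | O=C1c2ccccc2C(=O)N1O | starting material
3 | 1,3-dioxoisoindolin-2-yl docosanoate | CCCCCCCCCCCCCCCCCCCCCC(=O)ON1C(=O)c2ccccc2C1=O | intermediate
4 | 2-phenylethanol | OCCc1ccccc1 | starting material
5 | bromoacetyl bromide | O=C(Br)CBr | starting material
6 | 2-phenylethyl 2-bromoacetate | O=C(CBr)OCCc1ccccc1 | intermediate
7 | bromo[2-oxo-2-(2-phenylethoxy)ethyl]zinc | Br[Zn]CC(=O)OCCc1ccccc1 | intermediate
8 | 2-phenylethyl tricosanoate | CCCCCCCCCCCCCCCCCCCCCCC(=O)OCCc1ccccc1 | target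

**Step count and risks**

Total step count: 4. Longest linear sequence: 3 steps (4 → 6 → 7 → 8); the other arm is 1 → 3 → 8.

Steps most likely to fail:

1. Step 4 (the proposed new coupling). The risks are slow transmetalation of the zinc enolate or a Ni enolate that is too weak a reductant for 3 (3 recovered), radical side products (henicosane, dotetracontane), enolate homocoupling to the succinate diester, and C-acylation of 7 by the activated ester. Fallback, known chemistry (Arndt–Eistert homologation): it sets out from 1 and comes back to the route at 8. Compound 1 is converted with (COCl)2 and catalytic DMF in CH2Cl2 into docosanoyl chloride F1. F1 is acylated with TMSCHN2 (THF/MeCN, 0 °C) to give 1-diazotricosan-2-one F2. Silver benzoate (10 mol%), Et3N and 4 (3 equiv) in THF at 50 °C then bring about the Wolff rearrangement to henicosylketene F3, which is trapped in the flask by 4 to give 8.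

2. Step 3 (Reformatsky reagent). The risks are Claisen-type self-condensation of the primary-alkyl zinc enolate, a low or drifting titre, and reductive dimerisation at the zinc surface. Fallback (deprotonation and transmetalation instead of zinc insertion): it sets out from 4 and comes back to the route at 7. Compound 4 is acetylated (Ac2O, pyridine, catalytic DMAP) to 2-phenylethyl acetate F4. F4 is deprotonated with LiHMDS in THF at −78 °C to lithium 1-(2-phenylethoxy)ethen-1-olate F5. F5 is transmetalated with ZnBr2 (1.0 equiv, −78 → 0 °C) to the same bromozinc enolate 7, used directly as its THF solution in step 4.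

3. Step 1 (redox-active ester). The risks are the poor solubility of the C22 acid, N-acylurea formation, and partial hydrolysis of 3 on silica. Fallback (acyl transfer from an acylimidazole instead of carbodiimide coupling): it sets out from 1 and comes back to the route at 3. Compound 1 is heated with carbonyldiimidazole (1.1 equiv, THF, 50 °C) to give 1-(1H-imidazol-1-yl)docosan-1-one F6. F6 is then treated in the same solvent with 2 (1.1 equiv, 50 °C) to give 3, which is purified by crystallisation only.

Further compounds
F1 | step 4 | docosanoyl chloride | CCCCCCCCCCCCCCCCCCCCCC(=O)Cl
F2 | step 4 | 1-diazotricosan-2-one | CCCCCCCCCCCCCCCCCCCCCC(=O)C=[N+]=[N-]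
F3 | step 4 | henicosylketene | CCCCCCCCCCCCCCCCCCCCCC=C=O
F4 | step 3 | 2-phenylethyl acetate | CC(=O)OCCc1ccccc1
F5 | step 3 | lithium 1-(2-phenylethoxy)ethen-1-olate | C=C(O[Li])OCCc1ccccc1
F6 | step 1 | 1-(1H-imidazol-1-yl)docosan-1-one | CCCCCCCCCCCCCCCCCCCCCC(=O)n1ccnc1
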